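**Retrosynthetic overview**

1. The target is (−)-epicatechin-(4β→8)-(+)-taxifolin. Upper flavan unit: rings A (phloroglucinol), B (catechol), C (pyran), atoms O1, C2, C3, C4, C4a, C8a. Taxifolin unit: rings D, E, F, atoms marked (D) or (F).
2. Last disconnections: nine benzyl ethers (hydrogenolysis) and the upper C3–OH, which is traced back to a C3–B(MIDA) bond (oxidation with retention).
3. Key disconnection: ring C is opened at C4–C4a and C2–C3 in one cationic [4+2] annulation (oxa-Povarov type). The partners are an O-aryl oxocarbenium ion (ring A–O1=C2–ring B, from a mixed acetal) and an (E)-alkenyl MIDA boronate on C8(D) of protected taxifolin.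
4. Enabling feature: C2 is an acetal-level carbon between O1 and ring B, and C4a is a C–H of ring A ortho to O1, so C4a=C8a–O1=C2 is a cationic 2-oxadiene. C4 is benzylic to the 2,4,6-trioxygenated ring D (its carbonyl is meta to C8(D)), and C3 can carry boron in place of OH.
5. Ring order: rings D, E, F come intact from (+)-taxifolin; rings A and B come from 3,5-bis(benzyloxy)phenol and 3,4-bis(benzyloxy)benzaldehyde; ring C is the only ring made, in step 7.

Key step: step 7

Assumption: the sense of induction of the chiral acid in step 7 cannot be assigned in advance; one calibration run settles which enantiomer leads to the 2R,3R,4R upper unit of the target.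

**Route**

Step 1
Reactants: 1 (+)-taxifolin, (2R,3R)
Product: 2 (2R,3R)-5,7,3',4'-tetra-O-benzyltaxifolin
Conditions: BnBr (4.4 equiv), K2CO3, DMF, Ar, 0 °C → rt
Reagents that add atoms: benzyl bromide, BrCc1ccccc1
Why: Williamson etherification of the four phenols (the hydrogen-bonded 5-OH last) leaves the much less acidic secondary 3-OH free, and the mild carbonate base used cold under argon should leave C2(F) and C3(F) untouched.

Step 2
Reactants: 2 (2R,3R)-5,7,3',4'-tetra-O-benzyltaxifolin
Product: 3 (2R,3R)-3,5,7,3',4'-penta-O-benzyltaxifolin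
Conditions: benzyl 2,2,2-trichloroacetimidate, TfOH (cat.), CH2Cl2/cyclohexane, 0 °C → rt
Reagents that add atoms: benzyl 2,2,2-trichloroacetimidate, N=C(OCc1ccccc1)C(Cl)(Cl)Cl
Why: Acid-catalysed O-benzylation with a trichloroacetimidate caps the α-hydroxy ketone without any base, so the base-sensitive ring F keeps its configuration.

Step 3
Reactants: 3 (2R,3R)-3,5,7,3',4'-penta-O-benzyltaxifolin
Product: 4 (2R,3R)-8-iodo-3,5,7,3',4'-penta-O-benzyltaxifolin
Conditions: NIS, TFA (cat.), CH2Cl2/MeCN, 0 °C → rt
Reagents that add atoms: N-iodosuccinimide, O=C1CCC(=O)N1I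
Why: Electrophilic aromatic iodination of the 5,7-dialkoxy ring D should go to C8(D), between O1 and 7-OBn, because C6(D) is shielded by two benzyloxy groups and no free 5-OH is present to direct to C6(D).

Step 4
Reactants: 4 (2R,3R)-8-iodo-3,5,7,3',4'-penta-O-benzyltaxifolin; 5 vinylboronic acid MIDA ester
Product: 6 (2R,3R)-8-[(E)-2-(MIDA-boryl)ethenyl]-3,5,7,3',4'-penta-O-benzyltaxifolin
Conditions: Pd(P(t-Bu)3)2 (5 mol %), Cy2NMe, MeCN/dioxane, 50 °C
Reagents that add atoms: none
Why: Mizoroki–Heck reaction at the terminal carbon of the vinyl boronate, in which the tetracoordinate boron cannot transmetalate under anhydrous amine-base conditions and syn β-hydride elimination gives the (E)-alkene.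

Step 5
Reactants: 7 3,4-bis(benzyloxy)benzaldehyde
Product: 8 3,4-bis(benzyloxy)benzaldehyde dimethyl acetal
Conditions: HC(OMe)3, p-TsOH·H2O (cat.), MeOH, rt
Reagents that add atoms: trimethyl orthoformate, COC(OC)OC; methanol, CO
Why: Acid-catalysed acetalisation, driven to completion by the orthoformate as water scavenger.

Step 6
Reactants: 8 3,4-bis(benzyloxy)benzaldehyde dimethyl acetal; 9 3,5-bis(benzyloxy)phenol
Product: 11 rac-1-{[3,5-bis(benzyloxy)phenoxy](methoxy)methyl}-3,4-bis(benzyloxy)benzene (mixed O-aryl O-methyl acetal), via α-chloro ether 10 (not isolated)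
Conditions: AcCl, SOCl2 (cat.), CH2Cl2, 0 °C → rt, evaporate; then 9, iPr2NEt, CH2Cl2, −20 → 0 °C
Reagents that add atoms: none
Why: Acetyl chloride exchanges one methoxy group for chloride (acetal to α-chloro ether) and the phenol is then O-alkylated under amine base as in a MOM-type etherification; the acetal carbon forms racemic, which does not matter because it becomes planar in step 7.

Step 7
Reactants: 6 (2R,3R)-8-[(E)-2-(MIDA-boryl)ethenyl]-3,5,7,3',4'-penta-O-benzyltaxifolin; 11 mixed O-aryl O-methyl acetal
Product: 13 nona-O-benzyl-3-deoxy-3-(MIDA-boryl)epicatechin-(4β→8)-taxifolin (upper unit 2,3-cis-3,4-trans), via oxocarbenium ion 12 (not isolated)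
Conditions: chiral imidodiphosphorimidate Brønsted acid built from two 3,3'-bis[3,5-bis(trifluoromethyl)phenyl]-BINOL units with P=N–SO2CF3 groups (5 mol %, the enantiomer that gives 13), 5 Å MS, CHCl3, −40 → −20 °C, 11 (1.2 equiv) added slowly
Reagents that add atoms: none
Why: Proposed new method: the chiral acid ionises the methoxy group of 11 to the (E)-O-aryl oxocarbenium ion 12, held as an ion pair with the confined chiral anion; the boron-bearing alkene carbon of 6 (future C3) attacks C2, the positive charge building at C4 is stabilised by the 2,4,6-trioxygenated ring D and by hyperconjugation with the C–B(MIDA) bond, ring A closes onto C4 through C4a, and loss of the C4a proton returns the acid. The closest known reactions are the Lewis-acid oxa-Povarov reaction of aryl oxocarbenium ions with styrenes to 2,4-disubstituted chromans and the imidodiphosphorimidate-catalysed asymmetric Prins reaction of styrenes; new are the alkenyl boronate as two-carbon partner with the boron kept, and control by a chiral anion. Ring C closes in the [4+2] mode (four atoms C4a=C8a–O1=C2 of 12 plus C3=C4 of 6), the second bond being a 6-endo Friedel–Crafts closure onto either of the two equivalent ortho carbons of ring A. C3 and C4 should come out trans because both bonds form on the same face of the (E)-alkene; C2 and C3 should come out cis because ring D, twisted out of the alkene plane by its two ortho oxygens and repelled by the peri 5-OBn group, takes the exo position and leaves B(MIDA) endo under O1 of the (E)-oxocarbenium ion, leading to the conformer with the C2 aryl group equatorial and the C3–B and C4–aryl bonds trans-diaxial; the absolute configuration at C2, and through the relative control at C3 and C4, is set by the face of 12 that the chiral anion leaves open, and because the taxifolin centres are fixed the other outcome is a diastereomer that chromatography removes. The step needs regioselectivity (C3, not C4, bonding to C2), secured jointly by the β-boron effect and the benzylic stabilisation at C4; retention of boron, secured by the tetracoordinate, non-Lewis-acidic MIDA boronate that cannot be attacked at boron; and chemoselectivity against Friedel–Crafts alkylation of free electron-rich rings by 12, secured by slow addition of 11 to the mixture of acid and alkene.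

Step 8
Reactants: 13 nona-O-benzyl-3-deoxy-3-(MIDA-boryl)epicatechin-(4β→8)-taxifolin
Product: 15 nona-O-benzyl-epicatechin-(4β→8)-taxifolin (upper 3-OH free), via boronic acid 14 (not isolated)
Conditions: aq NaHCO3, MeOH/THF, 40 °C; then NaBO3·4H2O, THF/H2O, rt (one pot)
Reagents that add atoms: sodium perborate (tetrahydrate; dimeric peroxoborate), [Na+].[Na+].O[B-]1(O)OO[B-](O)(O)OO1
Why: Mild base releases the boronic acid from the MIDA cage and perborate oxidises the C–B bond by 1,2-migration with retention, so the C3 oxygen appears cis to the C2 aryl group and trans to the C4 aryl group.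

Step 9
Reactants: 15 nona-O-benzyl-epicatechin-(4β→8)-taxifolin
Product: 16 (−)-epicatechin-(4β→8)-(+)-taxifolin (CNP0210692.1)
Conditions: H2 (1 atm), Pd(OH)2/C, THF/MeOH/H2O, rt; Sephadex LH-20
Reagents that add atoms: none
Why: Hydrogenolysis of the nine benzyl ethers over Pd(OH)2/C under neutral conditions should leave the aryl ketone, the benzylic C–O bonds of rings C and F, and all five stereocentres untouched.

**Compound list**

1 | (+)-taxifolin, (2R,3R) | O=C1c2c(O)cc(O)cc2O[C@H](c2ccc(O)c(O)c2)[C@H]1O | starting material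
2 | (2R,3R)-5,7,3',4'-tetra-O-benzyltaxifolin | O=C1c2c(OCc3ccccc3)cc(OCc3ccccc3)cc2O[C@H](c2ccc(OCc3ccccc3)c(OCc3ccccc3)c2)[C@H]1O | intermediate
3 | (2R,3R)-3,5,7,3',4'-penta-O-benzyltaxifolin | O=C1c2c(OCc3ccccc3)cc(OCc3ccccc3)cc2O[C@H](c2ccc(OCc3ccccc3)c(OCc3ccccc3)c2)[C@H]1OCc1ccccc1 | intermediate
4 | (2R,3R)-8-iodo-3,5,7,3',4'-penta-O-benzyltaxifolin | O=C1c2c(OCc3ccccc3)cc(OCc3ccccc3)c(I)c2O[C@H](c2ccc(OCc3ccccc3)c(OCc3ccccc3)c2)[C@H]1OCc1ccccc1 | intermediate
5 | vinylboronic acid MIDA ester | C=C[B-]12OC(=O)C[N+]1(C)CC(=O)O2 | starting material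
6 | (2R,3R)-8-[(E)-2-(MIDA-boryl)ethenyl]-3,5,7,3',4'-penta-O-benzyltaxifolin | O=C1c2c(OCc3ccccc3)cc(OCc3ccccc3)c(/C=C/[B-]34OC(=O)C[N+]3(C)CC(=O)O4)c2O[C@H](c2ccc(OCc3ccccc3)c(OCc3ccccc3)c2)[C@H]1OCc1ccccc1 | intermediate
7 | 3,4-bis(benzyloxy)benzaldehyde | O=Cc1ccc(OCc2ccccc2)c(OCc2ccccc2)c1 | starting material
8 | 3,4-bis(benzyloxy)benzaldehyde dimethyl acetal | COC(OC)c1ccc(OCc2ccccc2)c(OCc2ccccc2)c1 | intermediate
9 | 3,5-bis(benzyloxy)phenol | Oc1cc(OCc2ccccc2)cc(OCc2ccccc2)c1 | starting material
10 | 1-[chloro(methoxy)methyl]-3,4-bis(benzyloxy)benzene (α-chloro ether) | COC(Cl)c1ccc(OCc2ccccc2)c(OCc2ccccc2)c1 | intermediate (not isolated)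
11 | rac-1-{[3,5-bis(benzyloxy)phenoxy](methoxy)methyl}-3,4-bis(benzyloxy)benzene | COC(Oc1cc(OCc2ccccc2)cc(OCc2ccccc2)c1)c1ccc(OCc2ccccc2)c(OCc2ccccc2)c1 | intermediate
12 | O-[3,5-bis(benzyloxy)phenyl] oxocarbenium ion of 3,4-bis(benzyloxy)benzaldehyde | C(=[O+]c1cc(OCc2ccccc2)cc(OCc2ccccc2)c1)c1ccc(OCc2ccccc2)c(OCc2ccccc2)c1 | intermediate (not isolated)
13 | nona-O-benzyl-3-deoxy-3-(MIDA-boryl)epicatechin-(4β→8)-taxifolin | O=C1c2c(OCc3ccccc3)cc(OCc3ccccc3)c([C@H]3c4c(OCc5ccccc5)cc(OCc5ccccc5)cc4O[C@H](c4ccc(OCc5ccccc5)c(OCc5ccccc5)c4)[C@@H]3[B-]56OC(=O)C[N+]5(C)CC(=O)O6)c2O[C@H](c2ccc(OCc3ccccc3)c(OCc3ccccc3)c2)[C@H]1OCc1ccccc1 | intermediate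
14 | corresponding C3 boronic acid | O=C1c2c(OCc3ccccc3)cc(OCc3ccccc3)c([C@H]3c4c(OCc5ccccc5)cc(OCc5ccccc5)cc4O[C@H](c4ccc(OCc5ccccc5)c(OCc5ccccc5)c4)[C@@H]3B(O)O)c2O[C@H](c2ccc(OCc3ccccc3)c(OCc3ccccc3)c2)[C@H]1OCc1ccccc1 | intermediate (not isolated)
15 | nona-O-benzyl-epicatechin-(4β→8)-taxifolin, upper 3-OH free | O=C1c2c(OCc3ccccc3)cc(OCc3ccccc3)c([C@H]3c4c(OCc5ccccc5)cc(OCc5ccccc5)cc4O[C@H](c4ccc(OCc5ccccc5)c(OCc5ccccc5)c4)[C@@H]3O)c2O[C@H](c2ccc(OCc3ccccc3)c(OCc3ccccc3)c2)[C@H]1OCc1ccccc1 | intermediate
16 | (−)-epicatechin-(4β→8)-(+)-taxifolin, CNP0210692.1 | O=C1c2c(O)cc(O)c([C@H]3c4c(O)cc(O)cc4O[C@H](c4ccc(O)c(O)c4)[C@@H]3O)c2O[C@H](c2ccc(O)c(O)c2)[C@H]1O | target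

**Step count and risks**

Total step count: 9. Longest linear sequence: 7 (steps 1, 2, 3, 4, 7, 8, 9).

Steps most likely to fail:

1. Step 7 (proposed new method). The cationic intermediate may lose boron by elimination to an allylic aryl ether instead of closing onto ring A; the oxocarbenium ion may alkylate free electron-rich rings intermolecularly; or facial selectivity may be poor. Fallback by the known flavan-4-yl cation coupling, setting out from compound 3 and returning at compound 15: commercial (−)-epicatechin is benzylated (BnBr, K2CO3, DMF) to 5,7,3',4'-tetra-O-benzyl-(−)-epicatechin F1. F1 is oxidised at C4 with DDQ in the presence of 2-ethoxyethanol in CH2Cl2 to the 4β-(2-ethoxyethoxy) ether F2. F2 is ionised with TMSOTf in CH2Cl2 at −78 °C in the presence of an excess of 3, which is recovered; Friedel–Crafts attack of C8(D) on the C4 cation, anti to the C3 oxygen, should give 15 directly.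

2. Step 8. The dihydroflavonol ring F may open or epimerise under the base needed to release the boronic acid, or the hindered axial boronate may oxidise sluggishly. Fallback from compound 13, returning at compound 15: the MIDA boronate is transligated with pinacol (NaHCO3, MeOH/THF, 45 °C) to the isolable pinacol boronate F4. F4 is then oxidised under anhydrous, base-free conditions with trimethylamine N-oxide in THF at 60 °C, and the resulting borate ester is cleaved in a neutral aqueous work-up to give 15.

3. Step 4. Oxidative addition and alkene insertion at the doubly ortho-substituted, electron-rich iodide may be slow, leading to protodeiodination. Fallback from compound 4, returning at compound 6: Stille coupling with tributyl(vinyl)stannane (Pd(PPh3)4, toluene, 90 °C, no base) gives the 8-vinyl compound F3. Cross-metathesis of F3 with 5 (second-generation Grubbs catalyst RuCl2(=CHPh)(PCy3)(H2IMes), CH2Cl2, 40 °C) should then deliver the (E)-alkenyl MIDA boronate 6.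

**Further compounds**

F1 | step 7 | 5,7,3',4'-tetra-O-benzyl-(−)-epicatechin | C1c2c(OCc3ccccc3)cc(OCc3ccccc3)cc2O[C@H](c2ccc(OCc3ccccc3)c(OCc3ccccc3)c2)[C@@H]1O
F2 | step 7 | 4β-(2-ethoxyethoxy)-5,7,3',4'-tetra-O-benzyl-(−)-epicatechin | CCOCCO[C@H]1c2c(OCc3ccccc3)cc(OCc3ccccc3)cc2O[C@H](c2ccc(OCc3ccccc3)c(OCc3ccccc3)c2)[C@@H]1O
F3 | step 4 | (2R,3R)-8-ethenyl-3,5,7,3',4'-penta-O-benzyltaxifolin | O=C1c2c(OCc3ccccc3)cc(OCc3ccccc3)c(C=C)c2O[C@H](c2ccc(OCc3ccccc3)c(OCc3ccccc3)c2)[C@H]1OCc1ccccc1
F4 | step 8 | nona-O-benzyl-3-deoxy-3-(pinacolboryl)epicatechin-(4β→8)-taxifolin | O=C1c2c(OCc3ccccc3)cc(OCc3ccccc3)c([C@H]3c4c(OCc5ccccc5)cc(OCc5ccccc5)cc4O[C@H](c4ccc(OCc5ccccc5)c(OCc5ccccc5)c4)[C@@H]3B5OC(C)(C)C(C)(C)O5)c2O[C@H](c2ccc(OCc3ccccc3)c(OCc3ccccc3)c2)[C@H]1OCc1ccccc1
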